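**Plan**

1. Numbering: hydrindane C1–C3, C3a, C4–C7, C7a (C3 carries the CH2 link, C4 the methyl carbinol, C7 bromine, C7a CH2OH); ring A C1′ (C–OAc), C3′ (CMe2), C4′ (CHBr).
2. Cuts: both C–Br bonds (each back to an axial alcohol, SN2 inversion); C3′–C4′ of ring A (tertiary radical onto a nitrile, giving the C4′ ketone); the three CH2 arms on C1′ (two epoxide openings from one 2-substituted allylic alcohol); C3–CH2 (conjugate allylation); C4–CH3; C3=C3a (aldol condensation); C7a–allyl (allylic alkylation of a β-keto ester).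
3. Forward: a purchased cyclohexane becomes the six-membered ring of the hydrindane, the cyclopentene is annulated, the side chain is attached at C3 and built up on C1′, and ring A is closed fourth from the end.
4. Enabling feature: C1′ of ring A is fully substituted with CH2 neighbours only, C3′ is 1,3 and C4′ is 1,4 to it. A methallyl arm (C2′, C3′) and a cyanoethyl arm (C6′, C5′, C4′) on C1′ therefore put a tertiary radical at C3′ six atoms from a nitrile carbon C4′, and 6-exo closure gives the CMe2–C(=O) unit that leads to the equatorial bromide.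
5. Stereochemistry: C7a from the chiral palladium catalyst; C7 from hydroxyl-directed reduction then inversion; C3, C3a and C4 from attack anti to the angular CH2OSi group; C1′ from Sharpless epoxidation; C4′ from the chair of ring A (equatorial hydride attack, then inversion).

Key step: step 15

Remark: 1 is taken as a purchased compound (otherwise one acylation of 1,4-dioxaspiro[4.5]decan-8-one with diethyl carbonate/NaH).
Abbreviations: TBDPS = tert-butyldiphenylsilyl; TES = triethylsilyl; Hyd = (3S,3aS,4R,7S,7aS)-7-bromo-4-hydroxy-4-methyl-7a-[(TBDPS-oxy)methyl]octahydro-1H-inden-3-yl.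

**Route**

Step 1
Reactants: 1 ethyl 8-oxo-1,4-dioxaspiro[4.5]decane-7-carboxylate; 2 allyl acetate
Product: 3 ethyl (7R)-8-oxo-7-(prop-2-en-1-yl)-1,4-dioxaspiro[4.5]decane-7-carboxylate
Conditions: [Pd(C3H5)Cl]2 (cat.), chiral DACH-phenyl bisphosphine ligand (cat., enantiomer that delivers 7R), TMG, toluene, 0 °C
Reagents that add atoms: none
Why: Tsuji–Trost asymmetric allylic alkylation of the stabilized β-keto ester enolate by the π-allylpalladium complex, in which the chiral ligand pocket selects the enolate face and sets the quaternary C7.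

Step 2
Reactants: 3 ethyl (7R)-8-oxo-7-(prop-2-en-1-yl)-1,4-dioxaspiro[4.5]decane-7-carboxylate
Product: 4 (7S)-7-(hydroxymethyl)-7-(prop-2-en-1-yl)-1,4-dioxaspiro[4.5]decan-8-one
Conditions: LDA (1.1 equiv), THF, −78 °C; then LiAlH4, −78 → 0 °C; aq. potassium sodium tartrate
Reagents that add atoms: none
Why: The ketone is masked in the flask as its lithium enolate (C9 is its only enolizable side), so that the hydride reduction should touch only the ester and no stereocentre changes (chemoselective ester reduction).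

Step 3
Reactants: 4 (7S)-7-(hydroxymethyl)-7-(prop-2-en-1-yl)-1,4-dioxaspiro[4.5]decan-8-one
Product: 5 (7S,8R)-7-(hydroxymethyl)-7-(prop-2-en-1-yl)-1,4-dioxaspiro[4.5]decan-8-ol
Conditions: Me4NBH(OAc)3, MeCN/AcOH, −25 °C
Reagents that add atoms: none
Why: Evans–Saksena hydroxyl-directed reduction, in which the primary alcohol binds boron and delivers hydride to the ketone face on its own side, so the new C8 hydroxyl should end up trans to CH2OH.

Step 4
Reactants: 5 (7S,8R)-7-(hydroxymethyl)-7-(prop-2-en-1-yl)-1,4-dioxaspiro[4.5]decan-8-ol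
Product: 7 (7S,8R)-7-(prop-2-en-1-yl)-7-[(TBDPS-oxy)methyl]-8-(TES-oxy)-1,4-dioxaspiro[4.5]decane, via primary TBDPS ether 6 (not isolated)
Conditions: TBDPSCl, imidazole, CH2Cl2, 0 °C; then TESOTf, 2,6-lutidine, −40 °C
Reagents that add atoms: tert-butyl(chloro)diphenylsilane, CC(C)(C)[Si](Cl)(c1ccccc1)c1ccccc1; triethylsilyl trifluoromethanesulfonate, CC[Si](CC)(CC)OS(=O)(=O)C(F)(F)F
Why: Silyl ether formation in order of steric access, the bulky chloride taking only the primary hydroxyl and the silyl triflate then capping the hindered secondary one, with no stereocentre touched.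

Step 5
Reactants: 7 (7S,8R)-7-(prop-2-en-1-yl)-7-[(TBDPS-oxy)methyl]-8-(TES-oxy)-1,4-dioxaspiro[4.5]decane
Product: 8 3-{(7S,8R)-7-[(TBDPS-oxy)methyl]-8-(TES-oxy)-1,4-dioxaspiro[4.5]decan-7-yl}propan-1-ol
Conditions: 9-BBN, THF, 0 °C → rt; then NaOH, H2O2, 0 °C
Reagents that add atoms: hydrogen peroxide, OO
Why: Anti-Markovnikov hydroboration–oxidation of the monosubstituted alkene with a bulky borane should give the primary alcohol.

Step 6
Reactants: 8 3-{(7S,8R)-7-[(TBDPS-oxy)methyl]-8-(TES-oxy)-1,4-dioxaspiro[4.5]decan-7-yl}propan-1-ol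
Product: 9 3-{(7S,8R)-7-[(TBDPS-oxy)methyl]-8-(TES-oxy)-1,4-dioxaspiro[4.5]decan-7-yl}propanal
Conditions: DMP, NaHCO3, CH2Cl2, 0 °C → rt
Reagents that add atoms: none
Why: Dess–Martin oxidation of the primary alcohol stops at the aldehyde and leaves silyl ethers and ketal intact.

Step 7
Reactants: 9 3-{(7S,8R)-7-[(TBDPS-oxy)methyl]-8-(TES-oxy)-1,4-dioxaspiro[4.5]decan-7-yl}propanal
Product: 11 (7R,7aS)-7-hydroxy-7a-[(TBDPS-oxy)methyl]-1,2,5,6,7,7a-hexahydro-4H-inden-4-one, via hydroxy keto aldehyde 10 (not isolated)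
Conditions: 1 M HCl, THF, rt; then piperidine, AcOH (cat.), PhH, 60 °C
Reagents that add atoms: water, O
Why: Acid hydrolysis frees the C4 ketone and the C7 alcohol, and an amine-salt-catalysed intramolecular aldol condensation (5-exo attack of the ketone enol at C3a on the aldehyde, then dehydration) should give the cyclopentene-fused enone, since enolization toward C5 leads only to a bridged aldol that cannot dehydrate.

Step 8
Reactants: 11 (7R,7aS)-7-hydroxy-7a-[(TBDPS-oxy)methyl]-1,2,5,6,7,7a-hexahydro-4H-inden-4-one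
Product: 12 (7S,7aS)-7-bromo-7a-[(TBDPS-oxy)methyl]-1,2,5,6,7,7a-hexahydro-4H-inden-4-one
Conditions: CBr4, PPh3, toluene, 60 °C
Reagents that add atoms: tetrabromomethane, BrC(Br)(Br)Br
Why: Appel reaction, in which bromide displaces the alkoxyphosphonium group from the rear (SN2), inverting C7 and placing bromine cis to the angular CH2OTBDPS group.

Step 9
Reactants: 12 (7S,7aS)-7-bromo-7a-[(TBDPS-oxy)methyl]-1,2,5,6,7,7a-hexahydro-4H-inden-4-one; 13 2-[(trimethylsilyl)methyl]prop-2-en-1-yl acetate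
Product: 14 (3S,3aS,7S,7aS)-3-[2-(acetoxymethyl)prop-2-en-1-yl]-7-bromo-7a-[(TBDPS-oxy)methyl]octahydro-4H-inden-4-one
Conditions: TiCl4, CH2Cl2, −78 °C; aq. NaHCO3
Reagents that add atoms: none
Why: Hosomi–Sakurai conjugate allylation, in which the allylsilane should attack C3 of the TiCl4-activated enone on the face opposite the angular CH2OTBDPS group and the titanium enolate should be protonated at C3a on that same face, giving the trans ring fusion with the C3 chain trans to C4.

Step 10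
Reactants: 14 (3S,3aS,7S,7aS)-3-[2-(acetoxymethyl)prop-2-en-1-yl]-7-bromo-7a-[(TBDPS-oxy)methyl]octahydro-4H-inden-4-one
Product: 15 (3S,3aS,4R,7S,7aS)-7-bromo-3-[2-(hydroxymethyl)prop-2-en-1-yl]-4-methyl-7a-[(TBDPS-oxy)methyl]octahydro-1H-inden-4-ol
Conditions: MeMgBr (excess), THF, −78 → 0 °C; then H2O
Reagents that add atoms: methylmagnesium bromide, C[Mg]Br
Why: Grignard 1,2-addition from the equatorial direction (axial attack is blocked by the syn-axial CH2OTBDPS group on C7a) should set C4 with methyl equatorial and hydroxyl axial, while the excess reagent cleaves the allylic acetate.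

Step 11
Reactants: 15 (3S,3aS,4R,7S,7aS)-7-bromo-3-[2-(hydroxymethyl)prop-2-en-1-yl]-4-methyl-7a-[(TBDPS-oxy)methyl]octahydro-1H-inden-4-ol
Product: 16 [(2R)-2-(Hyd-methyl)oxiran-2-yl]methanol
Conditions: Ti(OiPr)4 (cat.), D-(−)-diethyl tartrate (cat.), t-BuOOH, 4 Å MS, CH2Cl2, −20 °C
Reagents that add atoms: tert-butyl hydroperoxide, CC(C)(C)OO
Why: Sharpless asymmetric epoxidation of the 2-substituted allylic alcohol, in which the tartrate (reagent control) selects the alkene face and sets the future C1′ of ring A.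

Step 12
Reactants: 16 [(2R)-2-(Hyd-methyl)oxiran-2-yl]methanol; 17 isopropenylmagnesium bromide
Product: 18 (2S)-2-(Hyd-methyl)-4-methylpent-4-ene-1,2-diol
Conditions: CuI (cat.), THF, −30 → 0 °C; then H2O
Reagents that add atoms: none
Why: Copper-catalysed Grignard opening of the 2,2-disubstituted epoxide at its CH2 terminus (SN2 at the less hindered carbon) installs the methallyl arm and leaves the C–O bond at the quaternary carbon, and hence its configuration, untouched.

Step 13
Reactants: 18 (2S)-2-(Hyd-methyl)-4-methylpent-4-ene-1,2-diol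
Product: 20 (2S)-2-(Hyd-methyl)-2-(2-methylprop-2-en-1-yl)oxirane, via primary tosylate 19 (not isolated)
Conditions: NaH, N-tosylimidazole, THF, 0 °C → rt
Reagents that add atoms: none
Why: Selective sulfonylation of the primary alkoxide followed by 3-exo-tet Williamson closure by the neighbouring tertiary alkoxide should give the new terminal epoxide with retention at the quaternary carbon.

Step 14
Reactants: 20 (2S)-2-(Hyd-methyl)-2-(2-methylprop-2-en-1-yl)oxirane
Product: 22 (4S)-4-acetoxy-4-(Hyd-methyl)-6-methylhept-6-enenitrile, via dilithium alkoxide 21 (not isolated)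
Conditions: MeCN, n-BuLi, THF, −78 °C; then 20, −78 → −20 °C; then Ac2O, −78 → 0 °C
Reagents that add atoms: acetonitrile, CC#N; acetic anhydride, CC(=O)OC(C)=O
Why: Epoxide opening by the nitrile-stabilized carbanion at the CH2 terminus installs the cyanoethyl arm, and the unhindered tertiary lithium alkoxide so formed is O-acylated in the flask, whereas the axial C4 alkoxide, syn-axial to CH2OTBDPS, should be too hindered to react.

Step 15
Reactants: 22 (4S)-4-acetoxy-4-(Hyd-methyl)-6-methylhept-6-enenitrile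
Product: 24 (1S)-1-(Hyd-methyl)-3,3-dimethyl-4-oxocyclohexyl acetate, via N–H ketimine 23 (not isolated)
Conditions: Fe(acac)3 (cat.), PhSiH3, EtOH, 60 °C; then 1 M HCl, THF, rt
Reagents that add atoms: water, O
Why: Hydrogen-atom transfer from the iron hydride formed from Fe(acac)3 and PhSiH3 to the CH2 terminus of the methallyl group gives the tertiary radical at C3′, which adds to the nitrile carbon C4′ to form the C3′–C4′ bond and a cyclic iminyl radical; reduction and protonation give the N–H imine, which aqueous acid hydrolyses to the ketone. The closest known reaction type is the hydrogen-atom-transfer-initiated reductive cyclization of alkene-tethered nitriles to α-quaternary cycloalkanones. Ring A closes in the 6-exo-dig mode. No stereocentre is formed (C3′ carries two methyls and C4′ is trigonal), so C1′ passes unchanged and later controls C4′ through the chair. The step needs Markovnikov hydrogen-atom transfer and ring closure ahead of simple alkene reduction or 1,2-acetoxy shift; the first is secured by the 1,1-disubstituted alkene, which can only give the tertiary radical, the second by the fully substituted C1′ in the tether (gem-dialkyl effect) and the absence of a fast hydrogen donor. The secondary bromide, silyl ether and tertiary acetate should be inert to these neutral conditions.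

Step 16
Reactants: 24 (1S)-1-(Hyd-methyl)-3,3-dimethyl-4-oxocyclohexyl acetate
Product: 25 (1S,4R)-4-hydroxy-1-(Hyd-methyl)-3,3-dimethylcyclohexyl acetate
Conditions: LiBH(s-Bu)3 (L-Selectride), THF, −78 °C; then H2O
Reagents that add atoms: none
Why: Ketone reduction by a bulky hydride, which should approach the chair (OAc axial and side chain equatorial at C1′) from the equatorial direction to avoid the axial hydrogens on C2′ and C6′, giving the axial C4′ alcohol trans to the acetate.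

Step 17
Reactants: 25 (1S,4R)-4-hydroxy-1-(Hyd-methyl)-3,3-dimethylcyclohexyl acetate
Product: 26 (1S,4S)-4-bromo-1-(Hyd-methyl)-3,3-dimethylcyclohexyl acetate
Conditions: CBr4, PPh3, toluene, 60 °C
Reagents that add atoms: tetrabromomethane, BrC(Br)(Br)Br
Why: Appel reaction with SN2 inversion should convert the axial alcohol into the equatorial bromide cis to the acetate, the tertiary C4 hydroxyl being too hindered to be activated.

Step 18
Reactants: 26 (1S,4S)-4-bromo-1-(Hyd-methyl)-3,3-dimethylcyclohexyl acetate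
Product: 27 (1S,4S)-4-bromo-1-{[(3S,3aS,4R,7S,7aS)-7-bromo-4-hydroxy-7a-(hydroxymethyl)-4-methyloctahydro-1H-inden-3-yl]methyl}-3,3-dimethylcyclohexyl acetate
Conditions: HF·pyridine, pyridine/THF, 0 °C → rt
Reagents that add atoms: none
Why: Fluoride-mediated desilylation cleaves the primary Si–O bond, while the tertiary acetate, the tertiary alcohol and both neopentylic bromides should be stable to buffered HF·pyridine.

**Compound list**

1 | ethyl 8-oxo-1,4-dioxaspiro[4.5]decane-7-carboxylate | CCOC(=O)C1CC2(CCC1=O)OCCO2 | starting material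
2 | allyl acetate | CC(=O)OCC=C | starting material
3 | ethyl (7R)-8-oxo-7-(prop-2-en-1-yl)-1,4-dioxaspiro[4.5]decane-7-carboxylate | C=CC[C@]1(C(=O)OCC)C(=O)CCC2(OCCO2)C1 | intermediate
4 | (7S)-7-(hydroxymethyl)-7-(prop-2-en-1-yl)-1,4-dioxaspiro[4.5]decan-8-one | C=CC[C@]1(CO)C(=O)CCC2(OCCO2)C1 | intermediate
5 | (7S,8R)-7-(hydroxymethyl)-7-(prop-2-en-1-yl)-1,4-dioxaspiro[4.5]decan-8-ol (8-OH trans to CH2OH) | C=CC[C@]1(CO)[C@H](O)CCC2(OCCO2)C1 | intermediate
6 | (7S,8R)-7-(prop-2-en-1-yl)-7-[(TBDPS-oxy)methyl]-1,4-dioxaspiro[4.5]decan-8-ol | C=CC[C@]1(CO[Si](c2ccccc2)(c3ccccc3)C(C)(C)C)[C@H](O)CCC4(OCCO4)C1 | intermediate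
7 | (7S,8R)-7-(prop-2-en-1-yl)-7-[(TBDPS-oxy)methyl]-8-(TES-oxy)-1,4-dioxaspiro[4.5]decane | C=CC[C@]1(CO[Si](c2ccccc2)(c3ccccc3)C(C)(C)C)[C@H](O[Si](CC)(CC)CC)CCC4(OCCO4)C1 | intermediate
8 | 3-{(7S,8R)-7-[(TBDPS-oxy)methyl]-8-(TES-oxy)-1,4-dioxaspiro[4.5]decan-7-yl}propan-1-ol | OCCC[C@]1(CO[Si](c2ccccc2)(c3ccccc3)C(C)(C)C)[C@H](O[Si](CC)(CC)CC)CCC4(OCCO4)C1 | intermediate
9 | 3-{(7S,8R)-7-[(TBDPS-oxy)methyl]-8-(TES-oxy)-1,4-dioxaspiro[4.5]decan-7-yl}propanal | O=CCC[C@]1(CO[Si](c2ccccc2)(c3ccccc3)C(C)(C)C)[C@H](O[Si](CC)(CC)CC)CCC4(OCCO4)C1 | intermediate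
10 | 3-{(1S,2R)-2-hydroxy-5-oxo-1-[(TBDPS-oxy)methyl]cyclohexyl}propanal | O=CCC[C@]1(CO[Si](c2ccccc2)(c3ccccc3)C(C)(C)C)[C@H](O)CCC(=O)C1 | intermediate
11 | (7R,7aS)-7-hydroxy-7a-[(TBDPS-oxy)methyl]-1,2,5,6,7,7a-hexahydro-4H-inden-4-one | C=2CC[C@]3(CO[Si](c4ccccc4)(c5ccccc5)C(C)(C)C)[C@H](O)CCC(=O)C3=2 | intermediate
12 | (7S,7aS)-7-bromo-7a-[(TBDPS-oxy)methyl]-1,2,5,6,7,7a-hexahydro-4H-inden-4-one | C=2CC[C@]3(CO[Si](c4ccccc4)(c5ccccc5)C(C)(C)C)[C@@H](Br)CCC(=O)C3=2 | intermediate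
13 | 2-[(trimethylsilyl)methyl]prop-2-en-1-yl acetate | CC(=O)OCC(=C)C[Si](C)(C)C | starting material
14 | (3S,3aS,7S,7aS)-3-[2-(acetoxymethyl)prop-2-en-1-yl]-7-bromo-7a-[(TBDPS-oxy)methyl]octahydro-4H-inden-4-one | CC(=O)OCC(=C)C[C@@H]2CC[C@]3(CO[Si](c4ccccc4)(c5ccccc5)C(C)(C)C)[C@@H](Br)CCC(=O)[C@@H]23 | intermediate
15 | (3S,3aS,4R,7S,7aS)-7-bromo-3-[2-(hydroxymethyl)prop-2-en-1-yl]-4-methyl-7a-[(TBDPS-oxy)methyl]octahydro-1H-inden-4-ol | OCC(=C)C[C@@H]2CC[C@]3(CO[Si](c4ccccc4)(c5ccccc5)C(C)(C)C)[C@@H](Br)CC[C@@](C)(O)[C@@H]23 | intermediate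
16 | [(2R)-2-(Hyd-methyl)oxiran-2-yl]methanol | C1O[C@]1(C[C@@H]2CC[C@]3(CO[Si](c4ccccc4)(c5ccccc5)C(C)(C)C)[C@@H](Br)CC[C@@](C)(O)[C@@H]23)CO | intermediate
17 | isopropenylmagnesium bromide | CC(=C)[Mg]Br | starting material
18 | (2S)-2-(Hyd-methyl)-4-methylpent-4-ene-1,2-diol | O[C@](CC(C)=C)(C[C@@H]2CC[C@]3(CO[Si](c4ccccc4)(c5ccccc5)C(C)(C)C)[C@@H](Br)CC[C@@](C)(O)[C@@H]23)CO | intermediate
19 | (2S)-2-hydroxy-2-(Hyd-methyl)-4-methylpent-4-en-1-yl 4-methylbenzenesulfonate | O[C@](CC(C)=C)(C[C@@H]2CC[C@]3(CO[Si](c4ccccc4)(c5ccccc5)C(C)(C)C)[C@@H](Br)CC[C@@](C)(O)[C@@H]23)COS(=O)(=O)c6ccc(C)cc6 | intermediate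
20 | (2S)-2-(Hyd-methyl)-2-(2-methylprop-2-en-1-yl)oxirane | O1[C@](CC(C)=C)(C[C@@H]2CC[C@]3(CO[Si](c4ccccc4)(c5ccccc5)C(C)(C)C)[C@@H](Br)CC[C@@](C)(O)[C@@H]23)C1 | intermediate
21 | dilithium alkoxide of (4S)-4-hydroxy-4-(Hyd-methyl)-6-methylhept-6-enenitrile (lithium on the chain oxygen and on the C4 oxygen of Hyd) | [Li]O[C@](CC(C)=C)(C[C@@H]2CC[C@]3(CO[Si](c4ccccc4)(c5ccccc5)C(C)(C)C)[C@@H](Br)CC[C@@](C)(O[Li])[C@@H]23)CCC#N | intermediate
22 | (4S)-4-acetoxy-4-(Hyd-methyl)-6-methylhept-6-enenitrile | CC(=O)O[C@](CC(C)=C)(C[C@@H]2CC[C@]3(CO[Si](c4ccccc4)(c5ccccc5)C(C)(C)C)[C@@H](Br)CC[C@@](C)(O)[C@@H]23)CCC#N | intermediate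
23 | (1S)-1-(Hyd-methyl)-4-imino-3,3-dimethylcyclohexyl acetate | CC(=O)O[C@]1(C[C@@H]2CC[C@]3(CO[Si](c4ccccc4)(c5ccccc5)C(C)(C)C)[C@@H](Br)CC[C@@](C)(O)[C@@H]23)CCC(=N)C(C)(C)C1 | intermediate
24 | (1S)-1-(Hyd-methyl)-3,3-dimethyl-4-oxocyclohexyl acetate | CC(=O)O[C@]1(C[C@@H]2CC[C@]3(CO[Si](c4ccccc4)(c5ccccc5)C(C)(C)C)[C@@H](Br)CC[C@@](C)(O)[C@@H]23)CCC(=O)C(C)(C)C1 | intermediate
25 | (1S,4R)-4-hydroxy-1-(Hyd-methyl)-3,3-dimethylcyclohexyl acetate (4-OH trans to OAc) | CC(=O)O[C@]1(C[C@@H]2CC[C@]3(CO[Si](c4ccccc4)(c5ccccc5)C(C)(C)C)[C@@H](Br)CC[C@@](C)(O)[C@@H]23)CC[C@@H](O)C(C)(C)C1 | intermediate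
26 | (1S,4S)-4-bromo-1-(Hyd-methyl)-3,3-dimethylcyclohexyl acetate | CC(=O)O[C@]1(C[C@@H]2CC[C@]3(CO[Si](c4ccccc4)(c5ccccc5)C(C)(C)C)[C@@H](Br)CC[C@@](C)(O)[C@@H]23)CC[C@H](Br)C(C)(C)C1 | intermediate
27 | (1S,4S)-4-bromo-1-{[(3S,3aS,4R,7S,7aS)-7-bromo-4-hydroxy-7a-(hydroxymethyl)-4-methyloctahydro-1H-inden-3-yl]methyl}-3,3-dimethylcyclohexyl acetate | CC(=O)O[C@]1(C[C@@H]2CC[C@]3(CO)[C@@H](Br)CC[C@@](C)(O)[C@@H]23)CC[C@H](Br)C(C)(C)C1 | target

**Totals and risks**

Total step count: 18. Longest linear sequence: 18 steps (from 1).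

Steps most likely to fail:

Step 8. The oxyphosphonium salt at the neopentylic C7 may collapse by elimination toward C6 or by a 1,2-shift from C7a faster than bromide can reach the hindered rear face. The fallback sets out from 11 and comes back at 14; it moves the substitution behind the conjugate allylation and changes the leaving group. Compound 11 is first allylated with 13 and TiCl4 to the trans-fused keto alcohol (3S,3aS,7R,7aS)-3-[2-(acetoxymethyl)prop-2-en-1-yl]-7-hydroxy-7a-[(TBDPS-oxy)methyl]octahydro-4H-inden-4-one F1, in which the C7 hydroxyl is locked axial. Tf2O and pyridine convert it into the C7 trifluoromethanesulfonate F2, and Bu4NBr in toluene should displace the triflate with inversion to give 14.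

Step 15. Premature reduction of the tertiary radical (net hydrogenation of the alkene) or a 1,2-shift of the neighbouring acetoxy group may outrun the slow addition to the nitrile. The fallback sets out from 20 and comes back at 24; it replaces the nitrile by a carbonyl acceptor, to which alkyl radicals add much faster. Epoxide 20 is opened with lithiated acetaldehyde N,N-dimethylhydrazone and the alkoxide is acetylated in the flask, giving the acetoxy hydrazone (4S)-4-acetoxy-4-(Hyd-methyl)-6-methylhept-6-enal N,N-dimethylhydrazone F3. CuCl2 in aqueous THF hydrolyses it to the acetoxy aldehyde (4S)-4-acetoxy-4-(Hyd-methyl)-6-methylhept-6-enal F4. Fe(acac)3 and PhSiH3 in EtOH then close ring A by 6-exo attack of the tertiary radical on the aldehyde, giving the cyclohexanol (1S)-4-hydroxy-1-(Hyd-methyl)-3,3-dimethylcyclohexyl acetate F5 as a mixture of C4′ epimers, and DMP oxidation converges on 24.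

Step 17. Elimination toward C5′, participation of the trans C1′ acetoxy group or a neopentyl-type methyl shift may compete with the SN2 displacement. The fallback sets out from 24 and comes back at 26 (it replaces steps 16 and 17); it sets the bromide under radical, thermodynamic control. KHMDS and PhNTf2 give the enol triflate (1R)-1-(Hyd-methyl)-5,5-dimethyl-4-(trifluoromethanesulfonyloxy)cyclohex-3-en-1-yl acetate F6. A nickel-catalysed triflate–bromide exchange (Ni(OAc)2·4H2O, Zn, 1,5-cyclooctadiene, LiBr, DMA/THF) gives the alkenyl bromide (1R)-4-bromo-1-(Hyd-methyl)-5,5-dimethylcyclohex-3-en-1-yl acetate F7. Hydrogen-atom-transfer hydrogenation (Mn(dpm)3, PhSiH3, t-BuOOH, i-PrOH) then reduces it through the α-bromo radical at C4′, which should take up hydrogen axially and so leave bromine equatorial, cis to the acetate, giving 26.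

**Further compounds**

F1 | step 8 | (3S,3aS,7R,7aS)-3-[2-(acetoxymethyl)prop-2-en-1-yl]-7-hydroxy-7a-[(TBDPS-oxy)methyl]octahydro-4H-inden-4-one | CC(=O)OCC(=C)C[C@@H]2CC[C@]3(CO[Si](c4ccccc4)(c5ccccc5)C(C)(C)C)[C@H](O)CCC(=O)[C@@H]23
F2 | step 8 | C7 trifluoromethanesulfonate of F1 | CC(=O)OCC(=C)C[C@@H]2CC[C@]3(CO[Si](c4ccccc4)(c5ccccc5)C(C)(C)C)[C@H](OS(=O)(=O)C(F)(F)F)CCC(=O)[C@@H]23
F3 | step 15 | (4S)-4-acetoxy-4-(Hyd-methyl)-6-methylhept-6-enal N,N-dimethylhydrazone | CC(=O)O[C@](CC(C)=C)(C[C@@H]2CC[C@]3(CO[Si](c4ccccc4)(c5ccccc5)C(C)(C)C)[C@@H](Br)CC[C@@](C)(O)[C@@H]23)CCC=NN(C)C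
F4 | step 15 | (4S)-4-acetoxy-4-(Hyd-methyl)-6-methylhept-6-enal | CC(=O)O[C@](CC(C)=C)(C[C@@H]2CC[C@]3(CO[Si](c4ccccc4)(c5ccccc5)C(C)(C)C)[C@@H](Br)CC[C@@](C)(O)[C@@H]23)CCC=O
F5 | step 15 | (1S)-4-hydroxy-1-(Hyd-methyl)-3,3-dimethylcyclohexyl acetate (C4′ epimers) | CC(=O)O[C@]1(C[C@@H]2CC[C@]3(CO[Si](c4ccccc4)(c5ccccc5)C(C)(C)C)[C@@H](Br)CC[C@@](C)(O)[C@@H]23)CCC(O)C(C)(C)C1
F6 | step 17 | (1R)-1-(Hyd-methyl)-5,5-dimethyl-4-(trifluoromethanesulfonyloxy)cyclohex-3-en-1-yl acetate | CC(=O)O[C@]1(C[C@@H]2CC[C@]3(CO[Si](c4ccccc4)(c5ccccc5)C(C)(C)C)[C@@H](Br)CC[C@@](C)(O)[C@@H]23)CC=C(OS(=O)(=O)C(F)(F)F)C(C)(C)C1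
F7 | step 17 | (1R)-4-bromo-1-(Hyd-methyl)-5,5-dimethylcyclohex-3-en-1-yl acetate | CC(=O)O[C@]1(C[C@@H]2CC[C@]3(CO[Si](c4ccccc4)(c5ccccc5)C(C)(C)C)[C@@H](Br)CC[C@@](C)(O)[C@@H]23)CC=C(Br)C(C)(C)C1
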